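A percentage point of the free monomer charged was my unit, and I had to say how many such points each new flask would hold as monomer in chains at its end.

| flask | free monomer | initiator | temperature | remark | time |
|---|---|---|---|---|---|
| teal | 0.067 M | 1.1 mol% | 15 °C | run made earlier |  |
| green | 0.15 M | 1.1 mol% | 40 °C | run made earlier |  |
| grey | 0.10 M | 1.7 mol% | 15 °C | run made earlier |  |
| ash | 0.10 M | 1.1 mol% | 40 °C |  | 25 h |
| birch | 0.10 M | 1.1 mol% | 60 °C |  | 25 h |
| maple | 0.10 M | 1.1 mol% | 20 °C |  | 25 h |

| run | time / h | monomer in chains / % | free monomer / % |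
|---|---|---|---|
| teal | 15.0 | 11.6 | 84.1 |
| teal | 30.0 | 19.4 | 71.7 |
| teal | 40.0 | 23.9 | 64.9 |
| teal | 48.0 | 28.5 | 59.7 |
| teal | 72.0 | 37.8 | 47.6 |
| green | 2.00 | 25.9 | 58.5 |
| green | 5.00 | 45.4 | 31.0 |
| green | 10.0 | 58.4 | 14.0 |
| green | 15.0 | 62.5 | 7.6 |
| green | 20.0 | 63.7 | 3.9 |
| grey | 6.00 | 6.2 | 90.0 |
| grey | 15.0 | 14.8 | 77.9 |
| grey | 30.0 | 26.9 | 61.7 |
| grey | 48.0 | 35.8 | 47.3 |
| grey | 72.0 | 47.7 | 34.3 |

(each reading ± 0.5 percentage points)



1. the flask with the highest amount of monomer in chains, in percent of the free monomer charged ("all alike" if they lie within 1.5 percentage points) (ash / birch / maple / all alike)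
2. final monomer in chains, as a percentage of the free monomer charged, in ash
3. final monomer in chains, as a percentage of the free monomer charged, in birch
4. final monomer in chains, as a percentage of the free monomer charged, in maple

I read the runs as a ladder of clocks. The first was the lifetime of free monomer in the green run, 3.73 h from its first reading and shorter than the 25 h of the new flasks, while the teal run gave 86.6 h, longer than that time. Taking the rate as the root of the initiator concentration, I found a factor of 15.5 between those temperatures. That put maple at 41.0 h. Green's selectivity, monomer in chains per point of free monomer lost, was 0.676 at 15.0 h, so I reckoned maple at 30.9%.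

The next clock sat in green's tail. By 20.0 h free monomer had fallen a further 3.7 percentage points, which at that selectivity should have added 2.5 points, yet chains rose 1.2 points. The miss of 1.3 points on 63.7% of chains reads as 244 h, the chain lifetime, a rough reading against a scatter of 0.5 points. I assumed it scales with the same factor, giving 27.3 h at birch's temperature and 2190 h at maple's. My first answer for ash and birch was green's last reading. Going round once more left ash there but took birch down to 25.5%.

The forecast named ash, with 62.6% in ash, 62% in birch and 30.7% in maple, on the grounds that “The chain share is about 0.70 at 15 °C and 0.665 at 40 °C, so roughly 0.69 at 20 °C and 0.64 at 60 °C”. On birch my reckoning differed from it.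

The simulation put ash highest, with 65.2% there, 44.0% in birch and 29.9% in maple. Birch ended above my reckoning of 25.5%, and it still held 41.9% at 250 h. On ash, the chain lifetime gives 6.68% of the charge moved out of chains by 25.0 h, and isomer of the product stood there at 6.21%.

    initiator → 2 initiating radical (k = 2.00 × 10⁻⁵ s⁻¹, Ea = 95.0 kJ mol⁻¹)
    2 growing radical → dead chain (k = 2.60 × 10⁸ M⁻¹ s⁻¹, Ea = 15.0 kJ mol⁻¹)
    free monomer + initiating radical → growing radical + monomer in chains (k = 13000 M⁻¹ s⁻¹, Ea = 16.0 kJ mol⁻¹)
    2 free monomer → homo dimer (k = 1.20 × 10⁻⁴ M⁻¹ s⁻¹, Ea = 79.0 kJ mol⁻¹)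
    free monomer + growing radical → monomer in chains + growing radical, rate k5*[growing radical]*[free monomer] (k = 4300 M⁻¹ s⁻¹, Ea = 42.0 kJ mol⁻¹)
    monomer in chains ⇌ isomer of the product (K = 0.800, k = 1.40 × 10⁻⁶ s⁻¹, Ea = 99.0 kJ mol⁻¹, ΔH = −2.00 kJ mol⁻¹)
    (constants at 40 °C)

In the flask maple left until 2.5 d, the chain lifetime of 2190 h gives 1.37% of the charge moved out of its 49.9% of chains. The computed isomer of the product there is 0.693%.

Readings and results stem from a simulated flask with constants of no real substance, and the scatter is random.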